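**Plan**

- Retrosynthetic cuts, in order: the phenol ester; the C2'–C3' bond of the diene (Suzuki coupling of a chroman (E)-alkenylboronate with a (Z)-iodoalkene); C1'=C2' (boryl-olefination of a chroman-2-carbaldehyde); the C4–C4a bond of the pyran ring (retro 1,2-shift to a spiro-fused oxolane); O1–C8a (retro-dearomatisation to a para-alkylphenol); C3–C4 (benzyl Grignard plus 2-methylglycidol ether).
- Enabling feature: in the benzopyran, O1 sits on C8a, the free OH on C6 para to it, and C4 on the adjacent C4a. This is the pattern a dienone–phenol shift leaves when a 1-oxaspiro[4.5]deca-6,9-dien-8-one (spiro carbon = C8a, carbonyl carbon = C6) passes its oxolane CH2 (C4) to the neighbouring ring carbon.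
- Forward order of rings: the benzene ring is bought as a para-substituted phenol; the oxolane is closed onto its ipso carbon by oxidative dearomatisation (step 4) and then enlarged to the dihydropyran with rearomatisation (step 5). The trimethylcyclohexene ring is bought and joined last through the diene.
- Stereochemistry: C2 (R) comes from (S)-2-methylglycidol and none of its four bonds is broken afterwards. The 1E alkene comes from a Takai–Utimoto olefination and the 3Z alkene from syn-carbocupration of propyne; both are carried through a stereoretentive Suzuki coupling.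

Key step: step 5

Assumption: the target is read as (2R) with a (1E,3Z)-diene, and (S)-2-methylglycidol and β-homocyclocitral are taken as commercial starting materials.

**Route**

Step 1
Reactants: 1 [(2S)-2-methyloxiran-2-yl]methanol ((S)-2-methylglycidol)
Product: 2 tert-butyl{[(2R)-2-methyloxiran-2-yl]methoxy}diphenylsilane
Conditions: TBDPSCl, imidazole, CH2Cl2, 0 °C → rt
Reagents that add atoms: tert-butyl(chloro)diphenylsilane (TBDPSCl), CC(C)(C)[Si](Cl)(c1ccccc1)c1ccccc1
Why: Imidazole-assisted silylation masks the primary hydroxyl for the Grignard step; the quaternary epoxide carbon is not touched, and the descriptor changes from S to R only because the silyloxymethyl group now outranks the ring CH2.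

Step 2
Reactants: 2 tert-butyl{[(2R)-2-methyloxiran-2-yl]methoxy}diphenylsilane; 3 1-(benzyloxy)-4-(chloromethyl)benzene
Product: 5 (2R)-4-[4-(benzyloxy)phenyl]-1-{[tert-butyl(diphenyl)silyl]oxy}-2-methylbutan-2-ol, via benzylic Grignard reagent 4 (not isolated)
Conditions: 3, Mg, THF, 0 °C; then 2, CuI (10 mol %), THF, −30 → 0 °C; aq. NH4Cl
Reagents that add atoms: none
Why: Copper-catalysed Grignard opening of a 2,2-disubstituted epoxide should occur by SN2 attack at the unsubstituted CH2 terminus, forging the future C3–C4 bond and leaving the tertiary carbinol centre, which is not attacked, with the configuration bought in with 1.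

Step 3
Reactants: 5 (2R)-4-[4-(benzyloxy)phenyl]-1-{[tert-butyl(diphenyl)silyl]oxy}-2-methylbutan-2-ol
Product: 6 4-[(3R)-4-{[tert-butyl(diphenyl)silyl]oxy}-3-hydroxy-3-methylbutyl]phenol
Conditions: H2 (1 atm), Pd/C (10 %), EtOAc, rt
Reagents that add atoms: none
Why: Hydrogenolysis of the aryl benzyl ether over palladium on carbon should free the phenol, while the silyl ether and the tertiary alcohol are inert in ethyl acetate.

Step 4
Reactants: 6 4-[(3R)-4-{[tert-butyl(diphenyl)silyl]oxy}-3-hydroxy-3-methylbutyl]phenol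
Product: 7 (2R)-2-({[tert-butyl(diphenyl)silyl]oxy}methyl)-2-methyl-1-oxaspiro[4.5]deca-6,9-dien-8-one
Conditions: PhI(OAc)2 (1.1 equiv), (CF3)2CHOH, 0 °C
Reagents that add atoms: none
Why: Oxidative dearomatisation of a para-alkylphenol by a hypervalent iodine reagent, with ipso capture by the tethered tertiary hydroxyl (5-exo spirocyclisation), is the standard entry to 1-oxaspiro[4.5]deca-6,9-dien-8-ones; the spiro carbon is no stereocentre because its two dienone arms are identical.

Step 5
Reactants: 7 (2R)-2-({[tert-butyl(diphenyl)silyl]oxy}methyl)-2-methyl-1-oxaspiro[4.5]deca-6,9-dien-8-one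
Product: 8 (2R)-2-({[tert-butyl(diphenyl)silyl]oxy}methyl)-2-methyl-3,4-dihydro-2H-chromen-6-ol
Conditions: BF3·OEt2 (1.2 equiv), CH2Cl2, −20 °C → rt
Reagents that add atoms: none
Why: Coordination of BF3 to the dienone oxygen should give a 4-oxycyclohexadienyl cation with positive charge on the two ring carbons flanking the spiro carbon; a suprafacial 1,2-shift of the oxolane CH2 (C4) from the spiro carbon to one of them leaves an oxocarbenium ion stabilised by O1, and loss of the proton from the carbon that received C4 restores the arene, so that the spiro carbon becomes C8a, the acceptor carbon C4a and the carbonyl carbon the C6 phenol. The closest known reaction type is the dienone–phenol rearrangement of 4-alkyl-4-alkoxycyclohexa-2,5-dienones (p-quinol ether to hydroquinone monoether) and the classical ring expansion of spiro[4.5]decadienones to tetralols. The dihydropyran ring is not closed by a cyclisation, so no Baldwin mode applies: it arises by one-carbon enlargement of the oxolane, the bond from C4 to the spiro carbon being exchanged for the C4–C4a bond. No new stereocentre is formed; C2 keeps its bonds to O1, C3, CH3 and the silyloxymethyl carbon throughout, so its (R) configuration is carried over, and the two dienone carbons next to the spiro centre lead to the same product. The step needs carbon and not oxygen migration and no heterolysis of the tertiary C2–O1 bond: carbon migration is favoured because only it leaves the cation on an oxygen-bearing carbon, and ionisation at C2 is disfavoured by the inductively withdrawing silyloxymethyl group and the absence of unsaturation at C2 at this stage.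

Step 6
Reactants: 8 (2R)-2-({[tert-butyl(diphenyl)silyl]oxy}methyl)-2-methyl-3,4-dihydro-2H-chromen-6-ol
Product: 9 (2R)-2-({[tert-butyl(diphenyl)silyl]oxy}methyl)-2-methyl-3,4-dihydro-2H-chromen-6-yl 2,2-dimethylpropanoate
Conditions: PivCl, Et3N, DMAP (cat.), CH2Cl2, 0 °C → rt
Reagents that add atoms: pivaloyl chloride, CC(C)(C)C(Cl)=O
Why: Acylation of the phenol, the only free hydroxyl, as a pivalate should shield the electron-rich hydroquinone monoether from the oxidant and the organometallic reagents to come.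

Step 7
Reactants: 9 (2R)-2-({[tert-butyl(diphenyl)silyl]oxy}methyl)-2-methyl-3,4-dihydro-2H-chromen-6-yl 2,2-dimethylpropanoate
Product: 10 (2R)-2-(hydroxymethyl)-2-methyl-3,4-dihydro-2H-chromen-6-yl 2,2-dimethylpropanoate
Conditions: TBAF, AcOH (1:1), THF, rt
Reagents that add atoms: none
Why: Fluoride cleavage of the primary silyl ether, buffered with acetic acid so that the aryl pivalate is not attacked.

Step 8
Reactants: 10 (2R)-2-(hydroxymethyl)-2-methyl-3,4-dihydro-2H-chromen-6-yl 2,2-dimethylpropanoate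
Product: 11 (2R)-2-formyl-2-methyl-3,4-dihydro-2H-chromen-6-yl 2,2-dimethylpropanoate
Conditions: Dess–Martin periodinane (DMP), CH2Cl2, 0 °C → rt
Reagents that add atoms: none
Why: Dess–Martin oxidation of the neopentyl-type primary alcohol should give the aldehyde, which has no alpha hydrogen and therefore cannot epimerise.

Step 9
Reactants: 11 (2R)-2-formyl-2-methyl-3,4-dihydro-2H-chromen-6-yl 2,2-dimethylpropanoate
Product: 12 (2R)-2-methyl-2-[(E)-2-(4,4,5,5-tetramethyl-1,3,2-dioxaborolan-2-yl)ethenyl]-3,4-dihydro-2H-chromen-6-yl 2,2-dimethylpropanoate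
Conditions: Cl2CHBpin (2 equiv), CrCl2 (8 equiv), LiI (4 equiv), THF, rt
Reagents that add atoms: 2-(dichloromethyl)-4,4,5,5-tetramethyl-1,3,2-dioxaborolane (Cl2CHBpin), ClC(Cl)B1OC(C)(C)C(C)(C)O1
Why: The Takai–Utimoto olefination (geminal dichromium reagent from the dichloromethylboronate and divalent chromium) converts aldehydes into (E)-alkenylboronates, the E geometry following from elimination through the less hindered beta-oxido chromium adduct.

Step 10
Reactants: 13 (2,6,6-trimethylcyclohex-1-en-1-yl)acetaldehyde (β-homocyclocitral)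
Product: 14 2-(2,6,6-trimethylcyclohex-1-en-1-yl)ethan-1-ol
Conditions: NaBH4, MeOH, 0 °C
Reagents that add atoms: none
Why: Borohydride reduction of the aldehyde; the tetrasubstituted ring alkene is inert and already in its most stable position.

Step 11
Reactants: 14 2-(2,6,6-trimethylcyclohex-1-en-1-yl)ethan-1-ol
Product: 15 2-(2-bromoethyl)-1,3,3-trimethylcyclohex-1-ene
Conditions: CBr4, PPh3, CH2Cl2, 0 °C
Reagents that add atoms: tetrabromomethane (CBr4), BrC(Br)(Br)Br
Why: Appel bromination of the primary alcohol under neutral conditions avoids acid that could move the ring alkene.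

Step 12
Reactants: 15 2-(2-bromoethyl)-1,3,3-trimethylcyclohex-1-ene; 16 propyne
Product: 20 2-[(3Z)-4-iodo-3-methylbut-3-en-1-yl]-1,3,3-trimethylcyclohex-1-ene, via homoallylic Grignard reagent 17 (not isolated), via alkylcopper reagent 18 (not isolated), via Z-alkenylcopper reagent 19 (not isolated)
Conditions: 15, Mg, Et2O, rt; CuBr·SMe2 (1 equiv), Et2O/Me2S, −45 °C; 16 (excess), −25 °C; then I2, THF, −50 → 0 °C
Reagents that add atoms: iodine (I2), II
Why: In the Normant carbocupration the alkylcopper reagent adds syn across propyne with the alkyl group at the internal carbon and copper at the terminus, so chain and copper are cis, and iodinolysis with retention should give the (Z)-iodoalkene.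

Step 13
Reactants: 12 (2R)-2-methyl-2-[(E)-2-(4,4,5,5-tetramethyl-1,3,2-dioxaborolan-2-yl)ethenyl]-3,4-dihydro-2H-chromen-6-yl 2,2-dimethylpropanoate; 20 2-[(3Z)-4-iodo-3-methylbut-3-en-1-yl]-1,3,3-trimethylcyclohex-1-ene
Product: 21 (2R)-2-methyl-2-[(1E,3Z)-4-methyl-6-(2,6,6-trimethylcyclohex-1-en-1-yl)hexa-1,3-dien-1-yl]-3,4-dihydro-2H-chromen-6-yl 2,2-dimethylpropanoate
Conditions: Pd(PPh3)4 (5 mol %), 3 M aq. K3PO4, THF, 45 °C, degassed
Reagents that add atoms: none
Why: Suzuki–Miyaura alkenyl–alkenyl coupling proceeds with retention at both partners, so the E geometry of 12 and the Z geometry of 20 should be transferred to the (1E,3Z)-diene.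

Step 14
Reactants: 21 (2R)-2-methyl-2-[(1E,3Z)-4-methyl-6-(2,6,6-trimethylcyclohex-1-en-1-yl)hexa-1,3-dien-1-yl]-3,4-dihydro-2H-chromen-6-yl 2,2-dimethylpropanoate
Product: 22 (2R)-2-methyl-2-[(1E,3Z)-4-methyl-6-(2,6,6-trimethylcyclohex-1-en-1-yl)hexa-1,3-dien-1-yl]-3,4-dihydro-2H-chromen-6-ol
Conditions: K2CO3 (0.3 equiv), MeOH/THF, rt, degassed; aq. NH4Cl
Reagents that add atoms: none
Why: Base-catalysed methanolysis of the aryl pivalate (transesterification) should liberate the phenol without acid, so the doubly allylic tertiary aryl ether and the diene geometry are left untouched.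

**Compound list**

1 | [(2S)-2-methyloxiran-2-yl]methanol ((S)-2-methylglycidol) | C[C@]1(CO)CO1 | starting material
2 | tert-butyl{[(2R)-2-methyloxiran-2-yl]methoxy}diphenylsilane | C[C@]1(CO[Si](c2ccccc2)(c2ccccc2)C(C)(C)C)CO1 | intermediate
3 | 1-(benzyloxy)-4-(chloromethyl)benzene | ClCc1ccc(OCc2ccccc2)cc1 | starting material
4 | [4-(benzyloxy)benzyl]magnesium chloride | Cl[Mg]Cc1ccc(OCc2ccccc2)cc1 | intermediate
5 | (2R)-4-[4-(benzyloxy)phenyl]-1-{[tert-butyl(diphenyl)silyl]oxy}-2-methylbutan-2-ol | C[C@](O)(CO[Si](c1ccccc1)(c1ccccc1)C(C)(C)C)CCc1ccc(OCc2ccccc2)cc1 | intermediate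
6 | 4-[(3R)-4-{[tert-butyl(diphenyl)silyl]oxy}-3-hydroxy-3-methylbutyl]phenol | C[C@](O)(CO[Si](c1ccccc1)(c1ccccc1)C(C)(C)C)CCc1ccc(O)cc1 | intermediate
7 | (2R)-2-({[tert-butyl(diphenyl)silyl]oxy}methyl)-2-methyl-1-oxaspiro[4.5]deca-6,9-dien-8-one | C[C@]1(CO[Si](c2ccccc2)(c2ccccc2)C(C)(C)C)CCC2(C=CC(=O)C=C2)O1 | intermediate
8 | (2R)-2-({[tert-butyl(diphenyl)silyl]oxy}methyl)-2-methyl-3,4-dihydro-2H-chromen-6-ol | C[C@]1(CO[Si](c2ccccc2)(c2ccccc2)C(C)(C)C)CCc2cc(O)ccc2O1 | intermediate
9 | (2R)-2-({[tert-butyl(diphenyl)silyl]oxy}methyl)-2-methyl-3,4-dihydro-2H-chromen-6-yl 2,2-dimethylpropanoate | C[C@]1(CO[Si](c2ccccc2)(c2ccccc2)C(C)(C)C)CCc2cc(OC(=O)C(C)(C)C)ccc2O1 | intermediate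
10 | (2R)-2-(hydroxymethyl)-2-methyl-3,4-dihydro-2H-chromen-6-yl 2,2-dimethylpropanoate | C[C@]1(CO)CCc2cc(OC(=O)C(C)(C)C)ccc2O1 | intermediate
11 | (2R)-2-formyl-2-methyl-3,4-dihydro-2H-chromen-6-yl 2,2-dimethylpropanoate | C[C@]1(C=O)CCc2cc(OC(=O)C(C)(C)C)ccc2O1 | intermediate
12 | (2R)-2-methyl-2-[(E)-2-(4,4,5,5-tetramethyl-1,3,2-dioxaborolan-2-yl)ethenyl]-3,4-dihydro-2H-chromen-6-yl 2,2-dimethylpropanoate | C[C@]1(/C=C/B2OC(C)(C)C(C)(C)O2)CCc2cc(OC(=O)C(C)(C)C)ccc2O1 | intermediate
13 | (2,6,6-trimethylcyclohex-1-en-1-yl)acetaldehyde (β-homocyclocitral) | CC1=C(CC=O)C(C)(C)CCC1 | starting material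
14 | 2-(2,6,6-trimethylcyclohex-1-en-1-yl)ethan-1-ol | CC1=C(CCO)C(C)(C)CCC1 | intermediate
15 | 2-(2-bromoethyl)-1,3,3-trimethylcyclohex-1-ene | CC1=C(CCBr)C(C)(C)CCC1 | intermediate
16 | propyne | CC#C | starting material
17 | [2-(2,6,6-trimethylcyclohex-1-en-1-yl)ethyl]magnesium bromide | CC1=C(CC[Mg]Br)C(C)(C)CCC1 | intermediate
18 | [2-(2,6,6-trimethylcyclohex-1-en-1-yl)ethyl]copper | CC1=C(CC[Cu])C(C)(C)CCC1 | intermediate
19 | [(1Z)-2-methyl-4-(2,6,6-trimethylcyclohex-1-en-1-yl)but-1-en-1-yl]copper | CC1=C(CC/C(C)=C\[Cu])C(C)(C)CCC1 | intermediate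
20 | 2-[(3Z)-4-iodo-3-methylbut-3-en-1-yl]-1,3,3-trimethylcyclohex-1-ene | CC1=C(CC/C(C)=C\I)C(C)(C)CCC1 | intermediate
21 | (2R)-2-methyl-2-[(1E,3Z)-4-methyl-6-(2,6,6-trimethylcyclohex-1-en-1-yl)hexa-1,3-dien-1-yl]-3,4-dihydro-2H-chromen-6-yl 2,2-dimethylpropanoate | CC1=C(CC/C(C)=C\C=C\[C@@]2(C)CCc3cc(OC(=O)C(C)(C)C)ccc3O2)C(C)(C)CCC1 | intermediate
22 | (2R)-2-methyl-2-[(1E,3Z)-4-methyl-6-(2,6,6-trimethylcyclohex-1-en-1-yl)hexa-1,3-dien-1-yl]-3,4-dihydro-2H-chromen-6-ol (CNP0275099.1) | CC1=C(CC/C(C)=C\C=C\[C@@]2(C)CCc3cc(O)ccc3O2)C(C)(C)CCC1 | target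

**Step count and risks**

Total: 14 steps. Longest linear sequence: 11 steps (steps 1 to 9, 13 and 14, from 1).

Steps most likely to fail:

Step 5. Oxygen could migrate instead of carbon, giving the regioisomeric phenol. The tertiary C2–O1 bond could undergo heterolysis with loss of configuration. The Lewis acid could also remove the silyl group. The fallback gives up the ring expansion and forms the O1–C8a bond by intramolecular palladium-catalysed aryl ether formation. It sets out from epoxide 2. CuI-catalysed opening with [5-(benzyloxy)-2-bromobenzyl]magnesium bromide F1, prepared from 4-(benzyloxy)-1-bromo-2-(bromomethyl)benzene and Mg in Et2O at 0 °C, should give (2R)-4-[5-(benzyloxy)-2-bromophenyl]-1-{[tert-butyl(diphenyl)silyl]oxy}-2-methylbutan-2-ol F2. Treatment with Pd(OAc)2, 2-(di-tert-butylphosphino)-1,1'-binaphthyl and Cs2CO3 in toluene at 80 °C should close the pyran ring to tert-butyl{[(2R)-6-(benzyloxy)-2-methyl-3,4-dihydro-2H-chromen-2-yl]methoxy}diphenylsilane F3. Hydrogenolysis (H2, Pd/C, EtOAc) comes back to the route at 8.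

Step 9. The hindered, alpha-quaternary aldehyde may convert incompletely, the E selectivity may erode, or the boronate may protodeboronate on purification. The fallback reverses the roles of the coupling partners and sets out from aldehyde 11. Takai iodo-olefination (CrCl2, CHI3, THF/dioxane) should give (2R)-2-[(E)-2-iodoethenyl]-2-methyl-3,4-dihydro-2H-chromen-6-yl 2,2-dimethylpropanoate F4. Iodide 20 is converted by t-BuLi (Et2O, −78 °C) into [(1Z)-2-methyl-4-(2,6,6-trimethylcyclohex-1-en-1-yl)but-1-en-1-yl]lithium F5 and by ZnCl2 into [(1Z)-2-methyl-4-(2,6,6-trimethylcyclohex-1-en-1-yl)but-1-en-1-yl]zinc chloride F6. Negishi coupling of F6 with F4 under Pd(PPh3)4 in THF at rt comes back at 21.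

Step 13. Zerovalent palladium could ionise the tertiary allylic aryl ether, leading to racemisation or ring opening through an allylpalladium species. The trisubstituted alkene could drift from Z to E, or the boronate could protodeboronate under the aqueous base. The fallback is a palladium-free, base-free coupling and sets out from aldehyde 11. Stannyl-olefination (CrCl2, Bu3SnCHBr2, LiI, THF/DMF) should give (2R)-2-methyl-2-[(E)-2-(tributylstannyl)ethenyl]-3,4-dihydro-2H-chromen-6-yl 2,2-dimethylpropanoate F7. Coupling of F7 with 20, mediated by monovalent copper thiophene-2-carboxylate (CuTC) in NMP at 0 °C, comes back at 21.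

**Further compounds**

F1 | step 5 | [5-(benzyloxy)-2-bromobenzyl]magnesium bromide | Br[Mg]Cc1cc(OCc2ccccc2)ccc1Br
F2 | step 5 | (2R)-4-[5-(benzyloxy)-2-bromophenyl]-1-{[tert-butyl(diphenyl)silyl]oxy}-2-methylbutan-2-ol | C[C@](O)(CO[Si](c1ccccc1)(c1ccccc1)C(C)(C)C)CCc1cc(OCc2ccccc2)ccc1Br
F3 | step 5 | tert-butyl{[(2R)-6-(benzyloxy)-2-methyl-3,4-dihydro-2H-chromen-2-yl]methoxy}diphenylsilane | C[C@]1(CO[Si](c2ccccc2)(c2ccccc2)C(C)(C)C)CCc2cc(OCc3ccccc3)ccc2O1
F4 | step 9 | (2R)-2-[(E)-2-iodoethenyl]-2-methyl-3,4-dihydro-2H-chromen-6-yl 2,2-dimethylpropanoate | C[C@]1(/C=C/I)CCc2cc(OC(=O)C(C)(C)C)ccc2O1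
F5 | step 9 | [(1Z)-2-methyl-4-(2,6,6-trimethylcyclohex-1-en-1-yl)but-1-en-1-yl]lithium | CC1=C(CC/C(C)=C\[Li])C(C)(C)CCC1
F6 | step 9 | [(1Z)-2-methyl-4-(2,6,6-trimethylcyclohex-1-en-1-yl)but-1-en-1-yl]zinc chloride | CC1=C(CC/C(C)=C\[Zn]Cl)C(C)(C)CCC1
F7 | step 13 | (2R)-2-methyl-2-[(E)-2-(tributylstannyl)ethenyl]-3,4-dihydro-2H-chromen-6-yl 2,2-dimethylpropanoate | C[C@]1(/C=C/[Sn](CCCC)(CCCC)CCCC)CCc2cc(OC(=O)C(C)(C)C)ccc2O1
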